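**Assumption:** the target has no stereocentre (it is achiral), so no enantiocontrol is needed; the only stereo element on the way is the E-alkene of the chalcone, which disappears on ring closure.

**Retrosynthetic overview**
1. Target 12 ⇐ O-methylation of flavonol 11 ⇐ C3-oxygenation (epoxidation, then acid isomerisation) of tangeretin 9.
2. Ring C of 9 ⇐ oxidative cyclisation of 2'-hydroxychalcone 7.
3. Key C–C bond: chalcone 7 ⇐ Claisen–Schmidt aldol condensation of acetophenone 4 with 4-methoxybenzaldehyde 5.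
4. Acetophenone 4 ⇐ 3,4,5-trimethoxyphenol 1 by ortho-acetylation, ring bromination and Cu-mediated methoxylation.
5. Ring order: rings A and B are bought as benzenoid building blocks; ring C is the only ring formed (step 5).

**Route**

Step 1
Reactants: 1 3,4,5-trimethoxyphenol
Product: 2 1-(6-hydroxy-2,3,4-trimethoxyphenyl)ethan-1-one
Conditions: AcOH, BF3·OEt2 (3 equiv), 85–90 °C, 3 h; then aq NaOAc
Reagents that add atoms: acetic acid, CC(=O)O
Why: Lewis-acid-promoted Friedel–Crafts (Fries-type) C-acetylation occurs ortho to the free OH, and the two open ring positions of 1 are equivalent, so only one product can form.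

Step 2
Reactants: 2 1-(6-hydroxy-2,3,4-trimethoxyphenyl)ethan-1-one
Product: 3 1-(3-bromo-2-hydroxy-4,5,6-trimethoxyphenyl)ethan-1-one
Conditions: NBS (1.05 equiv), MeCN, 0 °C to rt, dark
Reagents that add atoms: N-bromosuccinimide, O=C1CCC(=O)N1Br
Why: electrophilic aromatic bromination goes to the single remaining ring CH (ortho to OH, para to OMe), which is far more reactive than the acetyl α-position under non-radical, non-acidic conditions.

Step 3
Reactants: 3 1-(3-bromo-2-hydroxy-4,5,6-trimethoxyphenyl)ethan-1-one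
Product: 4 1-(2-hydroxy-3,4,5,6-tetramethoxyphenyl)ethan-1-one
Conditions: NaOMe (25 wt% in MeOH, 8 equiv), CuBr (0.3 equiv), DMF, 110 °C, N2; then aq HCl
Reagents that add atoms: sodium methoxide, [Na+].[O-]C
Why: Ullmann-type copper-catalysed methoxylation of an ortho-bromophenoxide, the same transformation as 5-bromovanillin to syringaldehyde; the ketone is protected from self-condensation as its unreactive phenoxide.

Step 4
Reactants: 4 1-(2-hydroxy-3,4,5,6-tetramethoxyphenyl)ethan-1-one; 5 4-methoxybenzaldehyde (1.2 equiv)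
Product: 7 (E)-1-(2-hydroxy-3,4,5,6-tetramethoxyphenyl)-3-(4-methoxyphenyl)prop-2-en-1-one, via aldol adduct 6 (not isolated)
Conditions: KOH (50% aq, 10 equiv), EtOH, rt, 24–48 h; then aq HCl to pH 3
Reagents that add atoms: none
Why: Claisen–Schmidt crossed aldol condensation between a methyl ketone and a non-enolisable aldehyde, with E1cB dehydration of the β-hydroxy ketone giving the thermodynamically favoured E-enone.

Step 5
Reactants: 7 (E)-1-(2-hydroxy-3,4,5,6-tetramethoxyphenyl)-3-(4-methoxyphenyl)prop-2-en-1-one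
Product: 9 tangeretin (5,6,7,8-tetramethoxy-2-(4-methoxyphenyl)-4H-chromen-4-one), via flavanone 8 (not isolated)
Conditions: I2 (0.1 equiv), DMSO, 120 °C, 2–4 h; then aq Na2S2O3 wash
Reagents that add atoms: none
Why: I2/DMSO oxidative cyclisation (intramolecular oxa-Michael addition, then iodine-catalysed dehydrogenation with DMSO as terminal oxidant) gives the flavone and avoids the aurone formation that 6'-methoxychalcones suffer under alkaline peroxide.

Step 6
Reactants: 9 tangeretin
Product: 11 3-hydroxytangeretin (3-hydroxy-5,6,7,8-tetramethoxy-2-(4-methoxyphenyl)-4H-chromen-4-one), via tangeretin epoxide 10 (not isolated)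
Conditions: pre-formed DMDO (ca. 0.08 M in acetone, 3 equiv in portions), CH2Cl2, 0 °C to rt, 12–24 h; concentrate; then p-TsOH·H2O (0.1 equiv), CH2Cl2, rt, 1 h
Reagents that add atoms: dimethyldioxirane, CC1(C)OO1
Why: neutral dioxirane epoxidation of the C2=C3 enol-ether bond followed by acid-catalysed epoxide opening to the C2 oxocarbenium ion and loss of H-3 gives the flavonol (a Rubottom-type oxidation), as established for 5-alkoxyflavones.

Step 7
Reactants: 11 3-hydroxytangeretin
Product: 12 3-methoxytangeretin (3,5,6,7,8-pentamethoxy-2-(4-methoxyphenyl)-4H-chromen-4-one)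
Conditions: MeI (3 equiv), K2CO3 (3 equiv), acetone, reflux, 6 h
Reagents that add atoms: iodomethane, CI
Why: Williamson O-methylation of the acidic 3-hydroxyl, the only free OH in the molecule, is clean and leaves the aryl methyl ethers and the pyranone untouched.

**Compound list**
1 | 3,4,5-trimethoxyphenol | COc1cc(O)cc(OC)c1OC | starting material
2 | 1-(6-hydroxy-2,3,4-trimethoxyphenyl)ethan-1-one | CC(=O)c1c(O)cc(OC)c(OC)c1OC | intermediate
3 | 1-(3-bromo-2-hydroxy-4,5,6-trimethoxyphenyl)ethan-1-one | CC(=O)c1c(O)c(Br)c(OC)c(OC)c1OC | intermediate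
4 | 1-(2-hydroxy-3,4,5,6-tetramethoxyphenyl)ethan-1-one | CC(=O)c1c(O)c(OC)c(OC)c(OC)c1OC | intermediate
5 | 4-methoxybenzaldehyde | COc1ccc(C=O)cc1 | starting material
6 | aldol adduct, racemic 3-hydroxy-1-(2-hydroxy-3,4,5,6-tetramethoxyphenyl)-3-(4-methoxyphenyl)propan-1-one (not isolated) | COc1ccc(C(O)CC(=O)c2c(O)c(OC)c(OC)c(OC)c2OC)cc1 | intermediate
7 | (E)-1-(2-hydroxy-3,4,5,6-tetramethoxyphenyl)-3-(4-methoxyphenyl)prop-2-en-1-one | COc1ccc(/C=C/C(=O)c2c(O)c(OC)c(OC)c(OC)c2OC)cc1 | intermediate
8 | flavanone, racemic 5,6,7,8-tetramethoxy-2-(4-methoxyphenyl)chroman-4-one (not isolated) | COc1ccc(C2CC(=O)c3c(OC)c(OC)c(OC)c(OC)c3O2)cc1 | intermediate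
9 | tangeretin, 5,6,7,8-tetramethoxy-2-(4-methoxyphenyl)-4H-chromen-4-one | COc1ccc(-c2cc(=O)c3c(OC)c(OC)c(OC)c(OC)c3o2)cc1 | intermediate
10 | tangeretin epoxide, racemic cis-fused 2,3-epoxy-5,6,7,8-tetramethoxy-2-(4-methoxyphenyl)chroman-4-one (not isolated) | COc1ccc(cc1)C12OC1C(=O)c1c(OC)c(OC)c(OC)c(OC)c1O2 | intermediate
11 | 3-hydroxytangeretin, 3-hydroxy-5,6,7,8-tetramethoxy-2-(4-methoxyphenyl)-4H-chromen-4-one | COc1ccc(-c2oc3c(OC)c(OC)c(OC)c(OC)c3c(=O)c2O)cc1 | intermediate
12 | 3-methoxytangeretin, 3,5,6,7,8-pentamethoxy-2-(4-methoxyphenyl)-4H-chromen-4-one (achiral) | COc1ccc(-c2oc3c(OC)c(OC)c(OC)c(OC)c3c(=O)c2OC)cc1 | target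

**Summary**
Total step count: 7. Longest linear sequence: 7 steps (1 to 12); aldehyde 5 is bought.

**Three steps most likely to fail**

Step 3 (copper-mediated methoxylation). The bromide is flanked by two oxygen substituents and the substrate carries an enolisable ketone, so protodebromination or condensation may lower the yield. The fallback sets out from 3 and postpones the methoxylation until ring C is closed. Bromoketone 3 is condensed with 5 (KOH, EtOH, rt) to give (E)-1-(3-bromo-2-hydroxy-4,5,6-trimethoxyphenyl)-3-(4-methoxyphenyl)prop-2-en-1-one F1. This is cyclised with I2 (0.1 equiv) in DMSO at 120 °C to 8-bromo-5,6,7-trimethoxy-2-(4-methoxyphenyl)-4H-chromen-4-one F2. F2 is then methoxylated with NaOMe/CuBr in DMF/MeOH at 110 °C, the known behaviour of 8-bromoflavones, and the route is rejoined at 9.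

Step 5 (I2/DMSO oxidative cyclisation). The HI formed can cleave the peri 5-methoxy group, and very electron-rich chalcones sometimes stall at the flavanone. The fallback sets out from 4 and builds ring C without any oxidation, by an intermolecular Claisen-type acylation. Ketone 4 is converted to its lithium polyanion (LiHMDS, 3.3 equiv, THF, −78 °C) and acylated on carbon with 4-methoxybenzoyl chloride (COc1ccc(C(Cl)=O)cc1) to give 1-(2-hydroxy-3,4,5,6-tetramethoxyphenyl)-3-(4-methoxyphenyl)propane-1,3-dione F3. Cyclodehydration of F3 (cat. H2SO4, AcOH, 95 °C) gives 9, where the route is rejoined.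

Step 6 (DMDO epoxidation). The C2=C3 bond of a flavone is electron-poor and reacts slowly, while the polymethoxylated rings may be over-oxidised. The fallback sets out from 9 and turns C3 into a nucleophile instead. Deprotonation at C3 with LDA (1.3 equiv, THF, −78 °C) and trapping with B(OMe)3 gives dimethyl [5,6,7,8-tetramethoxy-2-(4-methoxyphenyl)-4-oxo-4H-chromen-3-yl]boronate F4. This is oxidised without isolation (H2O2, AcOH, 0 °C to rt) to flavonol 11, where the route is rejoined.

**Further compounds**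
F1 | step 3 | (E)-1-(3-bromo-2-hydroxy-4,5,6-trimethoxyphenyl)-3-(4-methoxyphenyl)prop-2-en-1-one | COc1ccc(/C=C/C(=O)c2c(O)c(Br)c(OC)c(OC)c2OC)cc1
F2 | step 3 | 8-bromo-5,6,7-trimethoxy-2-(4-methoxyphenyl)-4H-chromen-4-one | COc1ccc(-c2cc(=O)c3c(OC)c(OC)c(OC)c(Br)c3o2)cc1
F3 | step 5 | 1-(2-hydroxy-3,4,5,6-tetramethoxyphenyl)-3-(4-methoxyphenyl)propane-1,3-dione | COc1ccc(C(=O)CC(=O)c2c(O)c(OC)c(OC)c(OC)c2OC)cc1
F4 | step 6 | dimethyl [5,6,7,8-tetramethoxy-2-(4-methoxyphenyl)-4-oxo-4H-chromen-3-yl]boronate | COc1ccc(-c2oc3c(OC)c(OC)c(OC)c(OC)c3c(=O)c2B(OC)OC)cc1
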